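The rate constants come from no measurement; the rest is arithmetic.

An easy step opens this flask: E turns into J by a first-order step, and the question is how much J stands at the end in each vessel.

    J → D (k1 = 3.78 × 10⁻⁴ s⁻¹)
    J + Z → J.Z (k2 = 0.0180 L mol⁻¹ s⁻¹)
    D ⇌ Q (K3 = 2.24, k3 = 2.51 × 10⁻⁴ s⁻¹)
    E → J (k4 = 0.00885 s⁻¹)

common to all: E 0.020 M; Z 1.00 mM
- east: time 30 min; everything together in a closed stirred flask, run for 30 min
- north-east: a single well-mixed tank run continuously and read at steady state, 30 min in it on average
- south: one stirred flow tank at steady state, fed with the mixture as stated, mean residence time 150 min
- south-east: time 30 min; plug flow through a tube for 30 min, no back-mixing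

* the set-up with the highest amount of J at the outlet or at the end, in percent of the E put in ("none" if the first two lie within 2 percentage points) (east / north-east / south / south-east / none)
* amount of J at the outlet or at the end, in percent of the E put in, east
* amount of J at the outlet or at the end, in percent of the E put in, north-east
* amount of J at the outlet or at the end, in percent of the E put in, south
* amount of J at the outlet or at the end, in percent of the E put in, south-east

- the stated concentrations are those of everything mixed, before any reaction; amounts are the same in each set-up
- run time (east): 30 min

**Making J.** E lives on average 1.88 min, short against the 30 min of the east flask. The spread of J's birth times may therefore be replaced by its mean: in the east flask, J behaves as if charged whole at 1.88 min.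

**Losing J.** J leaves by two routes, to D with k1 and onto Z with k2·c(Z), and nothing in the scheme leads back from D to J. Holding c(Z) at its charge makes the second route pseudo-first-order, worth 1.80 × 10⁻⁵ s⁻¹ against 3.78 × 10⁻⁴ s⁻¹. The two constants add, and their reciprocal is 42.1 min: the mean lifetime of J against both routes. Z is charged at 5.00% of E, so c(Z) may fall; with the Z route struck from the reckoning, the lifetime reads 44.1 min.

**Flask and tube.** Every element of the south-east tube spends the same 30 min as the contents of the east flask, so this reckoning gives both exp(−(t − mean birth time)/lifetime), which is 51.3% of the E put in.

**The tanks.** In a stirred tank, residence times spread exponentially about the mean τ. Averaging J's survival over them gives lifetime/(lifetime + τ), and the mean of a falling exponential lies above its value at the mean. Conversion of E adds the factor τ/(τ + mean life of E). With c(Z) still held at its charge, the north-east tank, at 30 min, is reckoned at 54.9%, which is 3.7 percentage points above the value reckoned for the tube, with the margin at 2 points. The south tank, at 150 min, is reckoned at 21.6%.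

**The forecast.** It names north-east, with 51.7% for the east flask, 51.7% for the tube, 55.2% for the north-east tank and 22% for the south tank. For the north-east tank it argues that “its residence-time spread favours a slowly decaying intermediate”. Its east value stands above the one reckoned here, by 0.40 points.

**The result.** The simulation puts north-east first at 55.2%, with 51.7% in the east flask, 51.7% in the tube and 22.0% in the south tank. The tube's answer has moved by 5 points at 26.1 min and at 34.4 min. Left for 300 min, the east flask reckoned through the lifetime holds 0.0841%, and the simulation reads 0.0998%.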